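(The readings are calculated with constants of no real substance; the scatter is artificial.)

A small charge carries this flask: 0.50 mM of free catalyst must go round 500 times on average to convert half of 0.50 M of starting material. I therefore write the balance of the reagent charged in the smaller amount: free catalyst, both intermediates and spent catalyst always add up to that charge.

the same everywhere: free catalyst 0.50 mM

|  | starting material | remark |
|---|---|---|
| Sunday's | 0.34 M | run made earlier |
| Thursday's | 0.75 M | run made earlier |
| flask | 0.50 M |  |

| run | time / min | product / % | starting material / % |
|---|---|---|---|
| Sunday's | 1.00 | 11.4 | 86.1 |
| Sunday's | 3.00 | 36.1 | 66.1 |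
| Sunday's | 6.00 | 54.7 | 46.0 |
| Sunday's | 8.00 | 65.1 | 35.0 |
| Sunday's | 12.0 | 79.6 | 20.6 |
| Sunday's | 15.0 | 83.2 | 16.1 |
| Sunday's | 20.0 | 89.8 | 9.0 |
| Thursday's | 3.00 | 24.1 | 75.0 |
| Thursday's | 6.00 | 41.3 | 59.9 |
| Thursday's | 8.00 | 51.1 | 49.0 |
| Thursday's | 12.0 | 60.4 | 38.5 |
| Thursday's | 15.0 | 69.4 | 29.4 |
| Thursday's | 20.0 | 75.9 | 23.5 |

(readings scatter by 1 percentage point)

* apparent order in free catalyst when 50 % of the starting material are converted (percent change of the rate of making product for one percent more free catalyst charged)
* factor on the rate of making product when 50 % of the starting material are converted if free catalyst is charged twice over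

- steps that have been proposed: catalyst intermediate A -> catalyst intermediate B; starting material + free catalyst -> catalyst intermediate A; catalyst intermediate B <-> free catalyst + product; catalyst intermediate B -> spent catalyst
- no earlier run changes the charge of free catalyst; that part of a forecast is a guess

I define the loss factor as the rate at a given amount of starting material with no product yet made, divided by the rate at the product of half conversion. Sunday's and Thursday's runs had the flask's catalyst charge, so I compare them at nearly the same starting material. Sunday's early rate is 0.0340 M min⁻¹ at 0.0808 M of product, and Thursday's late rate is 0.0159 M min⁻¹ at 0.476 M. A straight line through these gives a loss factor of 1.43.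

The second way stays inside Sunday's run, where the first-order constant falls from 0.138 min⁻¹ to 0.104 min⁻¹. The same line gives 1.35, which is lower. This way cheats: over the first 6.00 min, Thursday's constant, 0.0854 min⁻¹, reads smaller than Sunday's, 0.129 min⁻¹, so this constant is larger at the smaller charge of starting material, and its fall inside Sunday's run understates the loss. I keep the first.

If the loss is catalyst death at a fixed cost per product, the order equals the loss factor and doubling gives 2.43. If product merely holds catalyst reversibly, the order is one and doubling gives two. No earlier run changes the charge of free catalyst, so I guess the midpoint: order 1.21, doubling 2.21. The forecast says order 1.2 and doubling 2.25, its doubling a little above mine: “The catalyst dependence itself remains a guess.”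

The flask gives order 1.2 and doubling 2.21.

    catalyst intermediate A → catalyst intermediate B (k = 7.81 s⁻¹)
    starting material + free catalyst → catalyst intermediate A (k = 7.51 L mol⁻¹ s⁻¹)
    catalyst intermediate B ⇌ free catalyst + product (K = 0.757 M, k = 8.55 s⁻¹)
    catalyst intermediate B → spent catalyst (k = 0.00187 s⁻¹)

My loss factor of 1.43 read the whole loss as death. Death is a part of that loss: in a run of the flask without the conversion of catalyst intermediate B into spent catalyst, the rate at half conversion is 1.21 times the actual one. In that same run, the order falls from 1.2 to 1.0.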